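## Retrosynthetic overview

1. Locants used: ring A is the arene (C4a, C5, C6 with CO2Me, C7 and C8 with OH, C8a); ring B is C1(Me)–C2–C3–C4 plus C4a/C8a; the side chain is C11(Me)–C12–C13–C14–C15(Me)–C16(OH). The target is (1R,4S,11S,15S).
2. Ring B is closed last, at C3–C4, by a copper hydride-catalysed enantioselective reductive cyclisation of an (E)-C4=C11 styrene onto a primary C3 bromide; the same event creates C4 and C11. The enabling feature is that C4 is bonded to ring A at C4a, so the C4=C11 alkene is a styrene that takes copper at C4, while C3 ends the C1–C2–C3 chain on the neighbouring ring-A atom C8a and so lies in 6-exo-tet reach of C4.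
3. The cyclisation precursor comes from a Suzuki coupling (C4a–C4) of an aryl bromide that carries C1 with an (E)-alkenyl boronate that carries C15.
4. Arene half: 2,2-dimethyl-1,3-benzodioxole (ring A with a temporary dioxole ring on O7/O8) → ortho-lithiation/borylation at C8a → Rh-catalysed asymmetric conjugate addition to ethyl crotonate (sets C1) → second ortho-lithiation at C6 (CO2Me) → bromination at C4a.
5. Side-chain half: hept-6-ynoic acid → Evans methylation (sets C15) → Cu-catalysed methylboration of the alkyne. Ring order: ring A and the dioxole are bought, ring B is made in the key step, the dioxole is opened in the last step.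

Key step: step 14

Assumption (chemistry): the face selectivity of the (R)-DTBM-SEGPHOS–CuH catalyst on the E-trisubstituted styrene is taken to follow that on E-β-alkylstyrenes; the mirror-image ligand would be used if it does not.

## Route

Step 1
Reactants: 1 2,2-dimethyl-1,3-benzodioxole
Product: 4 (2,2-dimethyl-1,3-benzodioxol-4-yl)boronic acid, via aryllithium 2 (not isolated), via lithium aryltriisopropoxyborate 3 (not isolated)
Conditions: n-BuLi, TMEDA, Et2O, 0 °C → rt; B(OiPr)3, −78 °C → rt; 1 M HCl, 0 °C
Reagents that add atoms: n-butyllithium, [Li]CCCC (lithium of 2 and 3 only); triisopropyl borate, CC(C)OB(OC(C)C)OC(C)C; water, O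
Why: Directed ortho-metalation: the dioxole oxygen coordinates n-BuLi and acidifies the neighbouring aromatic C–H (the 2-position is quaternary, so no other site competes), and the aryllithium is trapped by the borate and hydrolysed to the boronic acid; no stereocentre is formed.

Step 2
Reactants: 4 (2,2-dimethyl-1,3-benzodioxol-4-yl)boronic acid (in excess); 5 ethyl (E)-but-2-enoate
Product: 6 ethyl (3R)-3-(2,2-dimethyl-1,3-benzodioxol-4-yl)butanoate
Conditions: Rh(acac)(C2H4)2 (3 mol%), (S)-BINAP (3.3 mol%), dioxane/H2O (10:1), 100 °C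
Reagents that add atoms: none
Why: Hayashi–Miyaura rhodium-catalysed asymmetric 1,4-addition: the aryl–rhodium–BINAP species inserts the E-enoate and water protonates the resulting oxa-π-allyl rhodium, C1 being set by the ligand, since the (S)-BINAP complex is known to deliver aryl groups to the C2-si face of E-crotonates and should thus give the 3R ester.

Step 3
Reactants: 6 ethyl (3R)-3-(2,2-dimethyl-1,3-benzodioxol-4-yl)butanoate
Product: 7 (3R)-3-(2,2-dimethyl-1,3-benzodioxol-4-yl)butan-1-ol
Conditions: LiAlH4, THF, 0 °C; NaOH/H2O work-up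
Reagents that add atoms: none
Why: Standard LiAlH4 reduction of an ester to the primary alcohol (the future C3 oxygen function); C1 carries no acidifying group and is not at risk, and the aryl acetonide is inert to hydride.

Step 4
Reactants: 7 (3R)-3-(2,2-dimethyl-1,3-benzodioxol-4-yl)butan-1-ol
Product: 8 tert-butyl[(3R)-3-(2,2-dimethyl-1,3-benzodioxol-4-yl)butoxy]dimethylsilane
Conditions: TBSCl, imidazole, DMF, rt
Reagents that add atoms: tert-butyldimethylsilyl chloride, CC(C)(C)[Si](C)(C)Cl
Why: Silyl ether formation masks the alcohol so that the next lithiation consumes only one equivalent of base and the C3 oxygen can later be exchanged for bromide.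

Step 5
Reactants: 8 tert-butyl[(3R)-3-(2,2-dimethyl-1,3-benzodioxol-4-yl)butoxy]dimethylsilane
Product: 10 methyl 7-[(2R)-4-{[tert-butyl(dimethyl)silyl]oxy}butan-2-yl]-2,2-dimethyl-1,3-benzodioxole-4-carboxylate, via aryllithium 9 (not isolated)
Conditions: s-BuLi, TMEDA, Et2O, −78 → −30 °C; then cannulated into excess ClCO2Me, THF, −78 °C
Reagents that add atoms: sec-butyllithium, [Li]C(C)CC (lithium of 9 only); methyl chloroformate, COC(=O)Cl
Why: Second directed ortho-metalation: C6 is the only remaining position ortho to a dioxole oxygen, and inverse addition of the aryllithium to excess methyl chloroformate should give the methyl ester without over-addition; C1 is untouched because the tertiary benzylic C–H is kinetically far less acidic than the oxygen-flanked aryl C–H.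

Step 6
Reactants: 10 methyl 7-[(2R)-4-{[tert-butyl(dimethyl)silyl]oxy}butan-2-yl]-2,2-dimethyl-1,3-benzodioxole-4-carboxylate
Product: 11 methyl 6-bromo-7-[(2R)-4-{[tert-butyl(dimethyl)silyl]oxy}butan-2-yl]-2,2-dimethyl-1,3-benzodioxole-4-carboxylate
Conditions: NBS, DMF, 0 °C → rt, dark
Reagents that add atoms: N-bromosuccinimide, O=C1CCC(=O)N1Br
Why: Electrophilic aromatic bromination: C4a is para to the C7 oxygen, ortho to the alkyl group and meta to the ester, whereas the only other free position (C5) is ortho to the deactivating ester, so bromine should enter at C4a.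

Step 7
Reactants: 11 methyl 6-bromo-7-[(2R)-4-{[tert-butyl(dimethyl)silyl]oxy}butan-2-yl]-2,2-dimethyl-1,3-benzodioxole-4-carboxylate
Product: 12 methyl 6-bromo-7-[(2R)-4-bromobutan-2-yl]-2,2-dimethyl-1,3-benzodioxole-4-carboxylate
Conditions: Ph3PBr2, CH2Cl2, 0 °C → rt
Reagents that add atoms: triphenylphosphine dibromide, Br[P+](c1ccccc1)(c1ccccc1)c1ccccc1.[Br-]
Why: Direct conversion of a primary silyl ether into the bromide with triphenylphosphine dibromide (oxyphosphonium formation, then SN2 by bromide at the primary carbon C3), a known one-step alternative to desilylation followed by an Appel reaction; C1 is not involved.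

Step 8
Reactants: 13 hept-6-ynoic acid; 14 (4S)-4-benzyl-1,3-oxazolidin-2-one
Product: 16 (4S)-4-benzyl-3-(hept-6-ynoyl)-1,3-oxazolidin-2-one, via hept-6-ynoic pivalic anhydride 15 (not isolated)
Conditions: PivCl, Et3N, THF, −20 °C; then 14, LiCl, rt
Reagents that add atoms: pivaloyl chloride, CC(C)(C)C(=O)Cl (atoms of 15 only)
Why: N-Acylation of the Evans oxazolidinone through the mixed pivalic anhydride (LiCl/Et3N protocol), which avoids an acid chloride and leaves the terminal alkyne untouched.

Step 9
Reactants: 16 (4S)-4-benzyl-3-(hept-6-ynoyl)-1,3-oxazolidin-2-one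
Product: 18 (4S)-4-benzyl-3-[(2S)-2-methylhept-6-ynoyl]-1,3-oxazolidin-2-one, via sodium Z-enolate 17 (not isolated)
Conditions: NaN(SiMe3)2 (1.05 equiv), THF, −78 °C; MeI, −78 → −40 °C
Reagents that add atoms: sodium bis(trimethylsilyl)amide, C[Si](C)(C)[N-][Si](C)(C)C.[Na+] (sodium of 17 only); iodomethane, CI
Why: Evans asymmetric alkylation: the chelated Z-sodium enolate is methylated on the face opposite to the benzyl group of the (4S)-auxiliary, which sets C15 as 2S in the acyl chain; the imide α-proton is far more acidic than the alkyne C–H, so one equivalent of base should enolise selectively.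

Step 10
Reactants: 18 (4S)-4-benzyl-3-[(2S)-2-methylhept-6-ynoyl]-1,3-oxazolidin-2-one
Product: 19 (2S)-2-methylhept-6-yn-1-ol
Conditions: LiBH4, MeOH (1 equiv), Et2O, 0 °C
Reagents that add atoms: none
Why: Reductive removal of the auxiliary with LiBH4 should give the primary alcohol C16 without enolisation of the C15 centre and return the oxazolidinone.

Step 11
Reactants: 19 (2S)-2-methylhept-6-yn-1-ol
Product: 20 tert-butyldimethyl{[(2S)-2-methylhept-6-yn-1-yl]oxy}silane
Conditions: TBSCl, imidazole, CH2Cl2, rt
Reagents that add atoms: tert-butyldimethylsilyl chloride, CC(C)(C)[Si](C)(C)Cl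
Why: Silyl ether formation protects O16 through the organometallic steps and lets it fall together with the acetonide in the final acid treatment.

Step 12
Reactants: 20 tert-butyldimethyl{[(2S)-2-methylhept-6-yn-1-yl]oxy}silane
Product: 22 tert-butyl{[(2S,6E)-2,6-dimethyl-7-(4,4,5,5-tetramethyl-1,3,2-dioxaborolan-2-yl)hept-6-en-1-yl]oxy}dimethylsilane, via β-boryl alkenylcopper 21 (not isolated)
Conditions: CuCl (10 mol%), Xantphos (10 mol%), NaOt-Bu, B2pin2, MeI, THF, rt
Reagents that add atoms: bis(pinacolato)diboron, CC1(C)OB(OC1(C)C)B1OC(C)(C)C(C)(C)O1; iodomethane, CI; copper chloride CuCl, Cl[Cu] (copper of 21 only)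
Why: Copper-catalysed carboboration (methylboration) of a terminal alkyne: LCu–Bpin adds syn with boron on the terminal carbon C4 and copper on C11, and the alkenylcopper is methylated by MeI with retention, so that boron and the new methyl group are cis and the alkenyl boronate is E.

Step 13
Reactants: 12 methyl 6-bromo-7-[(2R)-4-bromobutan-2-yl]-2,2-dimethyl-1,3-benzodioxole-4-carboxylate; 22 tert-butyl{[(2S,6E)-2,6-dimethyl-7-(4,4,5,5-tetramethyl-1,3,2-dioxaborolan-2-yl)hept-6-en-1-yl]oxy}dimethylsilane
Product: 23 methyl 7-[(2R)-4-bromobutan-2-yl]-6-[(1E,6S)-7-{[tert-butyl(dimethyl)silyl]oxy}-2,6-dimethylhept-1-en-1-yl]-2,2-dimethyl-1,3-benzodioxole-4-carboxylate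
Conditions: Pd(OAc)2 (5 mol%), SPhos (10 mol%), K3PO4, toluene/H2O (10:1), 60 °C
Reagents that add atoms: none
Why: Suzuki–Miyaura coupling forms C4a–C4 with retention of the alkene geometry; a biarylphosphine–palladium catalyst handles the ortho-branched aryl bromide and inserts into C(sp2)–Br much faster than into the unactivated primary C(sp3)–Br, which is kept for the next step.

Step 14
Reactants: 23 methyl 7-[(2R)-4-bromobutan-2-yl]-6-[(1E,6S)-7-{[tert-butyl(dimethyl)silyl]oxy}-2,6-dimethylhept-1-en-1-yl]-2,2-dimethyl-1,3-benzodioxole-4-carboxylate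
Product: 25 methyl (6S,9R)-6-[(2S,6S)-7-{[tert-butyl(dimethyl)silyl]oxy}-6-methylheptan-2-yl]-2,2,9-trimethyl-6,7,8,9-tetrahydronaphtho[1,2-d][1,3]dioxole-4-carboxylate, via benzylic organocopper 24 (not isolated)
Conditions: Cu(OAc)2 (5 mol%), (R)-DTBM-SEGPHOS (5.5 mol%), LiOMe, MeSiH(OMe)2, THF, rt → 40 °C
Reagents that add atoms: copper diacetate, CC(=O)[O-].CC(=O)[O-].[Cu+2] (copper of 24 only)
Why: Proposed new method: LCuH, formed from Cu(OAc)2, the bisphosphine and the silane, adds syn across the C4=C11 bond with copper at the benzylic, less substituted C4 and hydride at C11, and the benzylic copper then displaces the primary bromide at C3 (SN2 at C3, retention at C4), after which LiOMe and the silane turn LCuBr back into LCuH. The closest known reaction type is the copper hydride-catalysed enantioselective intramolecular hydroalkylation of β-monosubstituted styrenes that carry an alkyl bromide, which gives cyclobutanes, cyclopentanes and indanes; new here are the β,β-disubstituted styrene and the tetralin ring size. Ring B is closed by a 6-exo-tet alkylation (C4 on C3), the ortho C1–C2–C3 tether on C8a holding C3 within reach. C11 is set by the face to which the ligand directs the hydride and C4 by the same syn addition followed by the stereoretentive alkylation, so the E geometry of the alkene fixes the like relationship (4S,11S or 4R,11R) and the ligand enantiomer chooses 4S,11S; the remote C1 centre takes no part, so the 1,4-trans relationship follows from catalyst control. The step needs regioselective hydrocupration (both the steric and the benzylic preference place copper on C4), no erosion at C11 (copper alkyls of this kind do not undergo β-hydride elimination or chain-walking) and chemoselectivity over reduction of the C–Br bond and of the ester (exchange of the methyl ester with LiOMe is degenerate).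

Step 15
Reactants: 25 methyl (6S,9R)-6-[(2S,6S)-7-{[tert-butyl(dimethyl)silyl]oxy}-6-methylheptan-2-yl]-2,2,9-trimethyl-6,7,8,9-tetrahydronaphtho[1,2-d][1,3]dioxole-4-carboxylate
Product: 26 methyl (5R,8S)-3,4-dihydroxy-8-[(2S,6S)-7-hydroxy-6-methylheptan-2-yl]-5-methyl-5,6,7,8-tetrahydronaphthalene-2-carboxylate
Conditions: TFA/H2O (9:1), 0 °C → rt; then MeOH
Reagents that add atoms: none
Why: Acid hydrolysis cleaves the aryl acetonide (to the catechol and acetone) and the primary TBS ether in one operation, conditions under which the methyl ester and the four stereocentres, none of them α to a carbonyl group, should be stable.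

## Compound list

1 | 2,2-dimethyl-1,3-benzodioxole | CC1(C)Oc2ccccc2O1 | starting material
2 | (2,2-dimethyl-1,3-benzodioxol-4-yl)lithium (not isolated) | [Li]c1cccc2OC(C)(C)Oc12 | intermediate
3 | lithium (2,2-dimethyl-1,3-benzodioxol-4-yl)tri(propan-2-yloxy)borate (not isolated) | [Li+].CC(C)O[B-](OC(C)C)(OC(C)C)c1cccc2OC(C)(C)Oc12 | intermediate
4 | (2,2-dimethyl-1,3-benzodioxol-4-yl)boronic acid | OB(O)c1cccc2OC(C)(C)Oc12 | intermediate
5 | ethyl (E)-but-2-enoate (ethyl crotonate) | C/C=C/C(=O)OCC | starting material
6 | ethyl (3R)-3-(2,2-dimethyl-1,3-benzodioxol-4-yl)butanoate | CCOC(=O)C[C@@H](C)c1cccc2OC(C)(C)Oc12 | intermediate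
7 | (3R)-3-(2,2-dimethyl-1,3-benzodioxol-4-yl)butan-1-ol | OCC[C@@H](C)c1cccc2OC(C)(C)Oc12 | intermediate
8 | tert-butyl[(3R)-3-(2,2-dimethyl-1,3-benzodioxol-4-yl)butoxy]dimethylsilane | CC(C)(C)[Si](C)(C)OCC[C@@H](C)c1cccc2OC(C)(C)Oc12 | intermediate
9 | {7-[(2R)-4-{[tert-butyl(dimethyl)silyl]oxy}butan-2-yl]-2,2-dimethyl-1,3-benzodioxol-4-yl}lithium (not isolated) | [Li]c1ccc([C@H](C)CCO[Si](C)(C)C(C)(C)C)c2OC(C)(C)Oc12 | intermediate
10 | methyl 7-[(2R)-4-{[tert-butyl(dimethyl)silyl]oxy}butan-2-yl]-2,2-dimethyl-1,3-benzodioxole-4-carboxylate | COC(=O)c1ccc([C@H](C)CCO[Si](C)(C)C(C)(C)C)c2OC(C)(C)Oc12 | intermediate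
11 | methyl 6-bromo-7-[(2R)-4-{[tert-butyl(dimethyl)silyl]oxy}butan-2-yl]-2,2-dimethyl-1,3-benzodioxole-4-carboxylate | COC(=O)c1cc(Br)c([C@H](C)CCO[Si](C)(C)C(C)(C)C)c2OC(C)(C)Oc12 | intermediate
12 | methyl 6-bromo-7-[(2R)-4-bromobutan-2-yl]-2,2-dimethyl-1,3-benzodioxole-4-carboxylate | COC(=O)c1cc(Br)c([C@H](C)CCBr)c2OC(C)(C)Oc12 | intermediate
13 | hept-6-ynoic acid | C#CCCCCC(=O)O | starting material
14 | (4S)-4-benzyl-1,3-oxazolidin-2-one | O=C1N[C@@H](Cc2ccccc2)CO1 | starting material
15 | hept-6-ynoic 2,2-dimethylpropanoic anhydride (not isolated) | C#CCCCCC(=O)OC(=O)C(C)(C)C | intermediate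
16 | (4S)-4-benzyl-3-(hept-6-ynoyl)-1,3-oxazolidin-2-one | C#CCCCCC(=O)N1[C@@H](Cc2ccccc2)COC1=O | intermediate
17 | sodium (Z)-enolate of 16 (not isolated) | C#CCCC/C=C(\[O-])N1[C@@H](Cc2ccccc2)COC1=O.[Na+] | intermediate
18 | (4S)-4-benzyl-3-[(2S)-2-methylhept-6-ynoyl]-1,3-oxazolidin-2-one | C#CCCC[C@H](C)C(=O)N1[C@@H](Cc2ccccc2)COC1=O | intermediate
19 | (2S)-2-methylhept-6-yn-1-ol | C#CCCC[C@H](C)CO | intermediate
20 | tert-butyldimethyl{[(2S)-2-methylhept-6-yn-1-yl]oxy}silane | C#CCCC[C@H](C)CO[Si](C)(C)C(C)(C)C | intermediate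
21 | β-boryl alkenylcopper from syn-borylcupration of 20, boron on C4 and copper on C11 (not isolated; Xantphos on copper not drawn) | CC1(C)OB(/C=C(\[Cu])CCC[C@H](C)CO[Si](C)(C)C(C)(C)C)OC1(C)C | intermediate
22 | tert-butyl{[(2S,6E)-2,6-dimethyl-7-(4,4,5,5-tetramethyl-1,3,2-dioxaborolan-2-yl)hept-6-en-1-yl]oxy}dimethylsilane | CC1(C)OB(/C=C(\C)CCC[C@H](C)CO[Si](C)(C)C(C)(C)C)OC1(C)C | intermediate
23 | methyl 7-[(2R)-4-bromobutan-2-yl]-6-[(1E,6S)-7-{[tert-butyl(dimethyl)silyl]oxy}-2,6-dimethylhept-1-en-1-yl]-2,2-dimethyl-1,3-benzodioxole-4-carboxylate | COC(=O)c1cc(/C=C(\C)CCC[C@H](C)CO[Si](C)(C)C(C)(C)C)c([C@H](C)CCBr)c2OC(C)(C)Oc12 | intermediate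
24 | benzylic organocopper from syn-hydrocupration of 23, copper on C4 and new hydrogen on C11 (not isolated; DTBM-SEGPHOS on copper not drawn) | COC(=O)c1cc([C@@H]([Cu])[C@@H](C)CCC[C@H](C)CO[Si](C)(C)C(C)(C)C)c([C@H](C)CCBr)c2OC(C)(C)Oc12 | intermediate
25 | methyl (6S,9R)-6-[(2S,6S)-7-{[tert-butyl(dimethyl)silyl]oxy}-6-methylheptan-2-yl]-2,2,9-trimethyl-6,7,8,9-tetrahydronaphtho[1,2-d][1,3]dioxole-4-carboxylate (the target with the catechol as acetonide and O16 as TBS ether) | COC(=O)c1cc2c(c3OC(C)(C)Oc13)[C@H](C)CC[C@H]2[C@@H](C)CCC[C@H](C)CO[Si](C)(C)C(C)(C)C | intermediate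
26 | methyl (5R,8S)-3,4-dihydroxy-8-[(2S,6S)-7-hydroxy-6-methylheptan-2-yl]-5-methyl-5,6,7,8-tetrahydronaphthalene-2-carboxylate | COC(=O)c1cc2c(c(O)c1O)[C@H](C)CC[C@H]2[C@@H](C)CCC[C@H](C)CO | target

## Step count and risks

Total step count: 15. Longest linear sequence: 10 steps (steps 1–7, then 13–15).

Steps most likely to fail:

Step 14. Hydrocupration of the twisted, β,β-disubstituted styrene may be too slow, so that reduction of the C3–Br bond or plain reduction of the alkene overtakes cyclisation, or the face selectivity may be low. The fallback uses known chemistry, sets out from 23 and comes back to the route at 25: ring B would be closed by a tin-free radical cyclisation with (Me3Si)3SiH and AIBN in toluene at 80 °C, the silane being added slowly. The primary C3 radical should add 6-exo-trig to C4, and the tertiary C11 radical should then take hydrogen from the silane. Catalyst control is given up in this variant: C4 would be set by the existing C1 centre through the chair-like transition state and C11 by 1,2-induction, so 25 would have to be separated from its C4/C11 isomers by preparative chromatography. This fallback makes no new compound (entry F0).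

Step 13. Slow oxidative addition at the ortho-branched aryl bromide may leave time for loss of the primary bromide (hydrolysis or elimination by the base, or insertion of palladium into C(sp3)–Br followed by β-hydride elimination) or for protodeboronation of 22. The fallback changes the order so that the coupling is done on an alcohol; it sets out from 11 and comes back at 23, and step 7 is then not needed. TBAF in THF would cleave the silyl ether of 11 to methyl 6-bromo-7-[(2R)-4-hydroxybutan-2-yl]-2,2-dimethyl-1,3-benzodioxole-4-carboxylate F1. Suzuki coupling of this alcohol with 22 under the conditions of step 13 would give methyl 6-[(1E,6S)-7-{[tert-butyl(dimethyl)silyl]oxy}-2,6-dimethylhept-1-en-1-yl]-7-[(2R)-4-hydroxybutan-2-yl]-2,2-dimethyl-1,3-benzodioxole-4-carboxylate F2. An Appel reaction (CBr4, PPh3, CH2Cl2, 0 °C) would then convert the C3 alcohol into the bromide 23.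

Step 12. Deprotonation of the terminal alkyne to a copper acetylide, borylcupration with the wrong regiochemistry (boron on C11), or protonation of the alkenylcopper 21 before it is methylated may each divert the reaction. The fallback sets out from 20 and comes back at 22. Negishi zirconium-catalysed carboalumination (Me3Al, Cp2ZrCl2 cat., CH2Cl2, 0 °C → rt; syn addition of methyl and aluminium with aluminium on the terminal carbon) would give [(1E,6S)-7-{[tert-butyl(dimethyl)silyl]oxy}-2,6-dimethylhept-1-en-1-yl]dimethylalumane F3. Iodine in THF at −30 °C would convert it with retention into tert-butyl{[(2S,6E)-7-iodo-2,6-dimethylhept-6-en-1-yl]oxy}dimethylsilane F4. Miyaura borylation of this iodide (B2pin2, PdCl2(dppf), KOPh, toluene, 50 °C) would give 22.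

## Further compounds

F0 | step 14 | none | none
F1 | step 13 | methyl 6-bromo-7-[(2R)-4-hydroxybutan-2-yl]-2,2-dimethyl-1,3-benzodioxole-4-carboxylate | COC(=O)c1cc(Br)c([C@H](C)CCO)c2OC(C)(C)Oc12
F2 | step 13 | methyl 6-[(1E,6S)-7-{[tert-butyl(dimethyl)silyl]oxy}-2,6-dimethylhept-1-en-1-yl]-7-[(2R)-4-hydroxybutan-2-yl]-2,2-dimethyl-1,3-benzodioxole-4-carboxylate | COC(=O)c1cc(/C=C(\C)CCC[C@H](C)CO[Si](C)(C)C(C)(C)C)c([C@H](C)CCO)c2OC(C)(C)Oc12
F3 | step 12 | [(1E,6S)-7-{[tert-butyl(dimethyl)silyl]oxy}-2,6-dimethylhept-1-en-1-yl]dimethylalumane | C[Al](C)/C=C(\C)CCC[C@H](C)CO[Si](C)(C)C(C)(C)C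
F4 | step 12 | tert-butyl{[(2S,6E)-7-iodo-2,6-dimethylhept-6-en-1-yl]oxy}dimethylsilane | I/C=C(\C)CCC[C@H](C)CO[Si](C)(C)C(C)(C)C
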